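**Retrosynthetic overview**
- Target ⇒ break the C8–CH2 bond: (2S)-6-prenylpinocembrin plus the o-quinone methide released from the Mannich base of 3-methylphloroacetophenone. C8 is the only free ring carbon, so there is no regiochemical choice.
- (2S)-6-Prenylpinocembrin ⇒ one open-chain δ-hydroxy β-methoxy-enone carrying a 5-prenyl-dioxinone. Acid closes the dihydropyranone (ring C, O1–C8a fixed), then heat unmasks an acylketene that closes the phloroglucinol (ring A) onto the pyranone C=C, in the same pot.
- Open-chain precursor ⇒ γ-dienolate of 5-prenyl-2,2,6-trimethyldioxinone (iodination, then Stille coupling) plus (S)-4-methoxy-6-phenyl-5,6-dihydropyran-2-one.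
- (S)-Lactone ⇒ benzaldehyde plus Brassard's diene by catalytic asymmetric hetero-Diels–Alder; this sets C2, the only stereocentre, and the lactone ring is opened again later.
- Ring order: temporary δ-lactone → ring C, then ring A in one operation; rings B and D are bought.

Assumption: compounds 1, 3, 5, 7 and 13 are purchased as such (3 and 13 are catalogue items, dearer than the others).

**Route**

Step 1
Reactants: 1 2,2,6-trimethyl-4H-1,3-dioxin-4-one
Product: 2 5-iodo-2,2,6-trimethyl-4H-1,3-dioxin-4-one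
Conditions: NIS (1.1 equiv), AcOH, 23 °C, dark
Reagents that add atoms: N-iodosuccinimide O=C1CCC(=O)N1I
Why: Electrophilic α-iodination of the vinylogous ester, whose C5 is the only nucleophilic ring carbon.

Step 2
Reactants: 2 5-iodo-2,2,6-trimethyl-4H-1,3-dioxin-4-one; 3 tributyl(3-methylbut-2-en-1-yl)stannane
Product: 4 2,2,6-trimethyl-5-(3-methylbut-2-en-1-yl)-4H-1,3-dioxin-4-one
Conditions: Pd2(dba)3 (2.5 mol%), AsPh3 (10 mol%), CuI (10 mol%), DMF, 50 °C
Reagents that add atoms: none
Why: Stille coupling of the α-iodo enoate, with reductive elimination at the primary terminus of the prenyl–Pd giving the linear prenyl group, at a temperature below the retro-[4+2] threshold of the dioxinone.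

Step 3
Reactants: 5 methyl (2E)-3-methoxybut-2-enoate
Product: 6 (1E)-1,3-dimethoxy-1-(trimethylsilyloxy)buta-1,3-diene (Brassard's diene)
Conditions: LDA (1.1 equiv), THF, −78 °C; TMSCl (1.2 equiv), −78 → 23 °C; distil
Reagents that add atoms: chlorotrimethylsilane C[Si](C)(C)Cl
Why: γ-Deprotonation of the β-methoxy enoate and O-silylation of the dienolate (silyl ketene acetal formation).

Step 4
Reactants: 6 Brassard's diene; 7 benzaldehyde
Product: 8 (6S)-4-methoxy-6-phenyl-5,6-dihydro-2H-pyran-2-one
Conditions: Ti(OiPr)4/(S)-BINOL (10 mol%), 4 Å MS, PhMe, 0 °C; then TFA (cat.), CH2Cl2, 0 °C; recrystallise to raise ee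
Reagents that add atoms: none
Why: Catalytic asymmetric hetero-Diels–Alder reaction (vinylogous Mukaiyama aldol then lactonisation) in which the chiral Ti–BINOL Lewis acid directs the diene to the Si face of the aldehyde and so sets the S centre; the sense is assigned by analogy with Ti–BINOL additions to benzaldehyde and must be confirmed by optical rotation, the antipodal ligand giving the enantiomer.

Step 5
Reactants: 4 2,2,6-trimethyl-5-(3-methylbut-2-en-1-yl)-4H-1,3-dioxin-4-one; 8 (6S)-4-methoxy-6-phenyl-5,6-dihydro-2H-pyran-2-one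
Product: 9 6-[(3E,6S)-6-hydroxy-4-methoxy-2-oxo-6-phenylhex-3-en-1-yl]-2,2-dimethyl-5-(3-methylbut-2-en-1-yl)-4H-1,3-dioxin-4-one
Conditions: 4 (2.2 equiv), LDA (2.2 equiv), THF, −78 °C; then 8 (1.0 equiv), −78 → −40 °C; AcOH quench at −78 °C; excess 4 recovered
Reagents that add atoms: none
Why: Crossed Claisen-type C-acylation of the lithium dienolate of the dioxinone by the lactone carbonyl, with attack only at the γ-carbon because C5 is blocked by prenyl, the second equivalent of dienolate deprotonating the product, and no bond to the stereocentre broken.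

Step 6
Reactants: 9 6-[(3E,6S)-6-hydroxy-4-methoxy-2-oxo-6-phenylhex-3-en-1-yl]-2,2-dimethyl-5-(3-methylbut-2-en-1-yl)-4H-1,3-dioxin-4-one
Product: 12 (2S)-5,7-dihydroxy-6-(3-methylbut-2-en-1-yl)-2-phenyl-2,3-dihydro-4H-chromen-4-one, via pyranone dioxinone 10 (not isolated), via acylketene 11 (not isolated)
Conditions: PPTS (10 mol%), PhMe (0.01 M), 50 °C, N2 sparge to remove MeOH; then 110 °C, 2 h
Reagents that add atoms: none
Why: Proposed new method: PPTS lets the C6'-OH add to the C2' ketone and the hemiketal ionise with help from the 4'-methoxy group (Stork–Danheiser-type transposition, net loss of MeOH) to give dihydropyranone 10 with O1–C8a fixed and the C–O bond at the stereocentre untouched, then retro-[4+2] of the dioxinone at 110 °C gives acylketene 11 whose ketene carbon is attacked by the nucleophilic α-carbon of the vinylogous ester (formally a 6π-electrocyclisation of the dienylketene enol) and the product tautomerises to the phenol, so C2 stays S and prenyl sits at C6 with C8 free by construction; the closest known reactions are acid cyclodehydration of δ-hydroxy β-dicarbonyls to dihydropyranones, thermal dioxinone-to-acylketene aromatisations and the dienylketene ring closure that ends a Danheiser benzannulation.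

Step 7
Reactants: 13 1-(2,4,6-trihydroxy-3-methylphenyl)ethan-1-one
Product: 14 1-{3-[(dimethylamino)methyl]-2,4,6-trihydroxy-5-methylphenyl}ethan-1-one
Conditions: 40% aq. Me2NH (1.1 equiv), 37% aq. HCHO (1.05 equiv), EtOH, 0 → 23 °C; filter the precipitate
Reagents that add atoms: formaldehyde C=O; dimethylamine CNC
Why: Mannich reaction at the single unsubstituted carbon of the acylphloroglucinol.

Step 8
Reactants: 12 (2S)-5,7-dihydroxy-6-(3-methylbut-2-en-1-yl)-2-phenyl-2,3-dihydro-4H-chromen-4-one; 14 1-{3-[(dimethylamino)methyl]-2,4,6-trihydroxy-5-methylphenyl}ethan-1-one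
Product: 16 (2S)-8-[(3-acetyl-2,4,6-trihydroxy-5-methylphenyl)methyl]-5,7-dihydroxy-6-(3-methylbut-2-en-1-yl)-2-phenyl-2,3-dihydro-4H-chromen-4-one, via ortho-quinone methide 15 (not isolated)
Conditions: 14 (1.3 equiv), AcOH (2 equiv), 1,4-dioxane, 80 °C, N2
Reagents that add atoms: none
Why: Acid-assisted loss of Me2NH from the o-hydroxybenzylamine gives o-quinone methide 15, which is captured by Friedel–Crafts-type conjugate addition of C8 of 12 (its only free ring carbon), under weakly acidic conditions that do not open the flavanone and so keep C2 as S.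

**Compound list**
1 | 2,2,6-trimethyl-4H-1,3-dioxin-4-one | CC1=CC(=O)OC(C)(C)O1 | starting material
2 | 5-iodo-2,2,6-trimethyl-4H-1,3-dioxin-4-one | CC1=C(I)C(=O)OC(C)(C)O1 | intermediate
3 | tributyl(3-methylbut-2-en-1-yl)stannane | CCCC[Sn](CCCC)(CCCC)CC=C(C)C | starting material
4 | 2,2,6-trimethyl-5-(3-methylbut-2-en-1-yl)-4H-1,3-dioxin-4-one | CC1=C(CC=C(C)C)C(=O)OC(C)(C)O1 | intermediate
5 | methyl (2E)-3-methoxybut-2-enoate | CO/C(C)=C/C(=O)OC | starting material
6 | (1E)-1,3-dimethoxy-1-(trimethylsilyloxy)buta-1,3-diene | C=C(OC)/C=C(/O[Si](C)(C)C)OC | intermediate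
7 | benzaldehyde | O=Cc1ccccc1 | starting material
8 | (6S)-4-methoxy-6-phenyl-5,6-dihydro-2H-pyran-2-one | COC1=CC(=O)O[C@H](c2ccccc2)C1 | intermediate
9 | 6-[(3E,6S)-6-hydroxy-4-methoxy-2-oxo-6-phenylhex-3-en-1-yl]-2,2-dimethyl-5-(3-methylbut-2-en-1-yl)-4H-1,3-dioxin-4-one | CC(C)=CCC1=C(CC(=O)/C=C(OC)\C[C@H](O)c2ccccc2)OC(C)(C)OC1=O | intermediate
10 | 2,2-dimethyl-5-(3-methylbut-2-en-1-yl)-6-{[(2S)-4-oxo-2-phenyl-3,4-dihydro-2H-pyran-6-yl]methyl}-4H-1,3-dioxin-4-one | CC(C)=CCC1=C(CC2=CC(=O)C[C@@H](c3ccccc3)O2)OC(C)(C)OC1=O | intermediate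
11 | 2-(3-methylbut-2-en-1-yl)-4-[(2S)-4-oxo-2-phenyl-3,4-dihydro-2H-pyran-6-yl]but-1-ene-1,3-dione (acylketene) | CC(C)=CCC(=C=O)C(=O)CC1=CC(=O)C[C@@H](c2ccccc2)O1 | intermediate
12 | (2S)-5,7-dihydroxy-6-(3-methylbut-2-en-1-yl)-2-phenyl-2,3-dihydro-4H-chromen-4-one | CC(C)=CCc1c(O)cc2c(c1O)C(=O)C[C@@H](c1ccccc1)O2 | intermediate
13 | 1-(2,4,6-trihydroxy-3-methylphenyl)ethan-1-one | CC(=O)c1c(O)cc(O)c(C)c1O | starting material
14 | 1-{3-[(dimethylamino)methyl]-2,4,6-trihydroxy-5-methylphenyl}ethan-1-one | CC(=O)c1c(O)c(C)c(O)c(CN(C)C)c1O | intermediate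
15 | 2-acetyl-3,5-dihydroxy-4-methyl-6-methylidenecyclohexa-2,4-dien-1-one (o-quinone methide) | CC(=O)C1=C(O)C(C)=C(O)C(=C)C1=O | intermediate
16 | (2S)-8-[(3-acetyl-2,4,6-trihydroxy-5-methylphenyl)methyl]-5,7-dihydroxy-6-(3-methylbut-2-en-1-yl)-2-phenyl-2,3-dihydro-4H-chromen-4-one | CC(=O)c1c(O)c(C)c(O)c(Cc2c(O)c(CC=C(C)C)c(O)c3c2O[C@H](c2ccccc2)CC3=O)c1O | target

**Count**
Total steps: 8. Longest linear sequence: 5 steps (3, 4, 5, 6, 8; the branch 1, 2, 5, 6, 8 is equally long).

**Three steps most likely to fail**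

Step 6 (two-ring cascade). The ketene may be intercepted before it closes onto the pyranone, or the ring closure may be slow. The fallback sets out from 9 and replaces the neutral ketene closure by an anionic Claisen condensation in separate operations. Only the acid stage is run (PPTS, PhMe, 50 °C) and dihydropyranone 10 is isolated. Heating 10 with MeOH (10 equiv) in PhMe at 110 °C traps the ketene as methyl 2-(3-methylbut-2-en-1-yl)-3-oxo-4-[(2S)-4-oxo-2-phenyl-3,4-dihydro-2H-pyran-6-yl]butanoate F1. Treating this with LiHMDS (3.3 equiv, THF, −78 → 0 °C) closes ring A by Dieckmann-type attack of the pyranone α-carbon on the ester. The fallback comes back to the route at 12.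

Step 5 (dienolate acylation by the lactone). The vinylogous-carbonate lactone may be too unreactive, may be enolised and ring-opened, or may take the nucleophile at C4. The fallback sets out from 8 and uses an acyclic, chelating acyl donor. MeNH(OMe)·HCl with i-PrMgCl (THF, −20 °C) opens 8 to (2E,5S)-5-hydroxy-N,3-dimethoxy-N-methyl-5-phenylpent-2-enamide F2. TBSCl with imidazole gives (2E,5S)-5-[(tert-butyldimethylsilyl)oxy]-N,3-dimethoxy-N-methyl-5-phenylpent-2-enamide F3. The dienolate of 4 is acylated by this amide through a stable chelated adduct to give the silyl ether of the keto-dioxinone F4. HF·pyridine (THF, 0 °C) removes the silyl group, and the fallback comes back to the route at 9.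

Step 8 (methylene coupling). The quinone methide from the fully substituted ring may form slowly or be lost before the hindered C8 of 12 captures it. The fallback sets out from 12 and reverses the roles. N,N-Dimethylmethyleneiminium iodide (CH2Cl2, 23 °C, NaHCO3 wash) aminomethylates C8 to give (2S)-8-[(dimethylamino)methyl]-5,7-dihydroxy-6-(3-methylbut-2-en-1-yl)-2-phenyl-2,3-dihydro-4H-chromen-4-one F5. Heating this with 13 (3 equiv) and AcOH in dioxane at 80 °C generates the flavanone quinone methide, which the cheap acetophenone, present in excess, traps at its single free carbon. The fallback comes back to the route at 16.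

**Further compounds**
F1 | step 6 | methyl 2-(3-methylbut-2-en-1-yl)-3-oxo-4-[(2S)-4-oxo-2-phenyl-3,4-dihydro-2H-pyran-6-yl]butanoate | CC(C)=CCC(C(=O)OC)C(=O)CC1=CC(=O)C[C@@H](c2ccccc2)O1
F2 | step 5 | (2E,5S)-5-hydroxy-N,3-dimethoxy-N-methyl-5-phenylpent-2-enamide | CON(C)C(=O)/C=C(OC)\C[C@H](O)c1ccccc1
F3 | step 5 | (2E,5S)-5-[(tert-butyldimethylsilyl)oxy]-N,3-dimethoxy-N-methyl-5-phenylpent-2-enamide | CON(C)C(=O)/C=C(OC)\C[C@H](O[Si](C)(C)C(C)(C)C)c1ccccc1
F4 | step 5 | 6-[(3E,6S)-6-[(tert-butyldimethylsilyl)oxy]-4-methoxy-2-oxo-6-phenylhex-3-en-1-yl]-2,2-dimethyl-5-(3-methylbut-2-en-1-yl)-4H-1,3-dioxin-4-one | CC(C)=CCC1=C(CC(=O)/C=C(OC)\C[C@H](O[Si](C)(C)C(C)(C)C)c2ccccc2)OC(C)(C)OC1=O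
F5 | step 8 | (2S)-8-[(dimethylamino)methyl]-5,7-dihydroxy-6-(3-methylbut-2-en-1-yl)-2-phenyl-2,3-dihydro-4H-chromen-4-one | CC(C)=CCc1c(O)c(CN(C)C)c2c(c1O)C(=O)C[C@@H](c1ccccc1)O2
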